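**Retrosynthetic overview**

- Labels: C7 is the carbonyl carbon, C8 the stereocentre, C9 its methyl group; ring A is the 3,4,5-trimethoxyphenyl group on C7, ring B the 2,6-dimethoxy-4-[(E)-propenyl]phenyl group on the C8 oxygen.
- Feature used: C7 carries ring A and so has no hydrogen-bearing carbon on that side; C8 is the only enolisable carbon. The C8–C9 bond is therefore cut last, by asymmetric methylation of the SAMP hydrazone of the achiral nor-methyl ketone.
- The hydrazone goes back to the ketone and SAMP; the ketone goes back at the C8–O ether bond to the propenylphenol and the bromoketone of ring A; the propenyl group comes from the allyl group of the commercial phenol.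
- No ring is formed at any stage; rings A and B are bought intact.

Key step: step 4

Remark (assumption): the azaenolate is taken to have the usual geometry, with the aryloxy group trans to nitrogen across C7=C8, so that the (S)-auxiliary gives 8S. The C=N geometry of the two hydrazones is left open in the SMILES, because both isomers lead to the same azaenolate and to the same ketone.

**Step 1**
Reactants: 1 4-allyl-2,6-dimethoxyphenol
Product: 2 2,6-dimethoxy-4-[(E)-prop-1-enyl]phenol
Conditions: RuHCl(CO)(PPh3)3 (cat.), toluene, 80 °C; crystallisation or chromatography to remove residual Z isomer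
Reagents that add atoms: none
Why: Ruthenium hydride-catalysed olefin isomerisation (hydrometalation, then β-hydride elimination) should move the double bond into conjugation with ring B and favour the thermodynamically preferred E isomer, and the free phenol is tolerated.

**Step 2**
Reactants: 2 2,6-dimethoxy-4-[(E)-prop-1-enyl]phenol; 3 2-bromo-1-(3,4,5-trimethoxyphenyl)ethanone
Product: 4 2-[2,6-dimethoxy-4-((E)-prop-1-enyl)phenoxy]-1-(3,4,5-trimethoxyphenyl)ethanone
Conditions: K2CO3, acetone, reflux
Reagents that add atoms: none
Why: Williamson ether synthesis, in which the phenoxide of 2 displaces bromide from the α-bromo ketone in a fast SN2 reaction that leaves the propenyl group untouched.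

**Step 3**
Reactants: 4 2-[2,6-dimethoxy-4-((E)-prop-1-enyl)phenoxy]-1-(3,4,5-trimethoxyphenyl)ethanone; 5 (S)-1-amino-2-(methoxymethyl)pyrrolidine (SAMP)
Product: 6 SAMP hydrazone of ketone 4 (auxiliary S; C=N geometry unspecified)
Conditions: 5 (1.3 equiv), pyridinium p-toluenesulfonate (cat.), 4 Å molecular sieves, toluene, 90 °C
Reagents that add atoms: none
Why: Acid-catalysed condensation of the ketone with the N-amino group of SAMP, driven by removal of water, should give the hydrazone, and the weakly acidic buffered medium should spare the electron-rich propenylarene.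

**Step 4**
Reactants: 6 SAMP hydrazone of ketone 4; 7 iodomethane
Product: 9 SAMP hydrazone of (2S)-2-[2,6-dimethoxy-4-((E)-prop-1-enyl)phenoxy]-1-(3,4,5-trimethoxyphenyl)propan-1-one (8S; auxiliary S; C=N geometry unspecified), via lithium azaenolate 8 (not isolated)
Conditions: LiN(i-Pr)2 (1.1 equiv, commercial solution), THF, −78 °C; then MeI, −100 °C to −78 °C; non-acidic work-up
Reagents that add atoms: iodomethane, CI
Why: LiN(i-Pr)2 removes a C8 proton of 6, the only acidic C–H next to the C7=N bond because C7 carries ring A on its other side, to give lithium azaenolate 8, in which the aryloxy group is expected trans to nitrogen across C7=C8, the pyrrolidine nitrogen syn to C8, and lithium bridged between the azaenolate nitrogen and the methoxymethyl oxygen. Iodomethane then alkylates C8 in an SN2 reaction on the face that this chelated auxiliary leaves open, forming the C8–C9 bond. The closest known reaction type is the Enders SAMP/RAMP hydrazone α-alkylation of ketones, which is established for α-oxygenated ketone hydrazones as well. No ring is closed. The new stereocentre C8 is controlled by the (S)-stereocentre of the auxiliary: transposing the sense known for simple ketone SAMP hydrazones (new alkyl group, old α-substituent and C7 in the same spatial order) gives 8S here because the aryloxy oxygen outranks C7. The step needs one azaenolate geometry, one face and mono-alkylation, secured respectively by the clash that an aryloxy group cis to nitrogen would have with the pyrrolidine, by the rigid lithium chelate at low temperature, and by the allylic strain that makes the C8–H of product 9 far less acidic than that of 6.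

**Step 5**
Reactants: 9 SAMP hydrazone of the (2S)-ketone
Product: 10 (2S)-2-[2,6-dimethoxy-4-((E)-prop-1-enyl)phenoxy]-1-(3,4,5-trimethoxyphenyl)propan-1-one
Conditions: saturated aqueous oxalic acid, Et2O, rt, vigorous stirring (two phases); auxiliary recovered from the aqueous layer
Reagents that add atoms: water, O
Why: Two-phase acidic hydrazone hydrolysis should remove the auxiliary as its water-soluble oxalate while the ketone stays in the ether layer, under conditions too mild to enolise C8 (configuration retained) and, unlike ozonolysis, harmless to the propenyl double bond.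

**Compound list**

1 | 4-allyl-2,6-dimethoxyphenol | C=CCc1cc(OC)c(O)c(OC)c1 | starting material
2 | 2,6-dimethoxy-4-[(E)-prop-1-enyl]phenol | C/C=C/c1cc(OC)c(O)c(OC)c1 | intermediate
3 | 2-bromo-1-(3,4,5-trimethoxyphenyl)ethanone | COc1cc(C(=O)CBr)cc(OC)c1OC | starting material
4 | 2-[2,6-dimethoxy-4-((E)-prop-1-enyl)phenoxy]-1-(3,4,5-trimethoxyphenyl)ethanone | C/C=C/c1cc(OC)c(OCC(=O)c2cc(OC)c(OC)c(OC)c2)c(OC)c1 | intermediate
5 | (S)-1-amino-2-(methoxymethyl)pyrrolidine (SAMP) | COC[C@@H]1CCCN1N | starting material
6 | SAMP hydrazone of ketone 4 (auxiliary S; C=N geometry unspecified) | C/C=C/c1cc(OC)c(OCC(=NN2CCC[C@H]2COC)c2cc(OC)c(OC)c(OC)c2)c(OC)c1 | intermediate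
7 | iodomethane | CI | starting material
8 | lithium azaenolate of 6 (aryloxy trans to N across C7=C8; formed in the flask) | C/C=C/c1cc(OC)c(O/C=C(/N([Li])N2CCC[C@H]2COC)c2cc(OC)c(OC)c(OC)c2)c(OC)c1 | intermediate
9 | SAMP hydrazone of ketone 10 (8S; auxiliary S; C=N geometry unspecified) | C/C=C/c1cc(OC)c(O[C@@H](C)C(=NN2CCC[C@H]2COC)c2cc(OC)c(OC)c(OC)c2)c(OC)c1 | intermediate
10 | (2S)-2-[2,6-dimethoxy-4-((E)-prop-1-enyl)phenoxy]-1-(3,4,5-trimethoxyphenyl)propan-1-one | C/C=C/c1cc(OC)c(O[C@@H](C)C(=O)c2cc(OC)c(OC)c(OC)c2)c(OC)c1 | target

**Step count**

Total steps: 5. Longest linear sequence: 5 steps (1 → 2 → 4 → 6 → 9 → 10).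

**Steps most likely to fail**

1. Step 4. Chelation of lithium by the aryloxy oxygen and its ortho-methoxy groups could turn the aryloxy group cis to nitrogen. The azaenolate geometry would then be mixed or reversed, so that facial selectivity is eroded or the 8R hydrazone forms.
 Fallback, from 2 to 10, taking the stereocentre from the chiral pool: Mitsunobu etherification of 2 with methyl (R)-lactate (C[C@@H](O)C(=O)OC; PPh3, diisopropyl azodicarboxylate, THF, 0 °C to rt) should give, with inversion, methyl (2S)-2-[2,6-dimethoxy-4-((E)-prop-1-enyl)phenoxy]propanoate F1. Treatment with MeNHOMe·HCl and i-PrMgCl (THF, −20 °C) should give the Weinreb amide (2S)-N-methoxy-N-methyl-2-[2,6-dimethoxy-4-((E)-prop-1-enyl)phenoxy]propanamide F2. Addition of 3,4,5-trimethoxyphenylmagnesium bromide F3 (made from 5-bromo-1,2,3-trimethoxybenzene and Mg in THF) at −20 to 0 °C, then aqueous NH4Cl work-up, should give 10.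

2. Step 5. Hydrolysis of the hindered, conjugated hydrazone may be slow, and prolonged contact with acid could allow enolisation of the aryl ketone and loss of configuration at C8.
 Fallback, from 9 to 10, activating the auxiliary as a leaving group first: N-methylation of 9 with excess iodomethane 7 (50 °C) should give the N-methylhydrazonium iodide of 9, F4 (methyl on the pyrrolidine nitrogen, configuration at that nitrogen undefined). Brief two-phase hydrolysis with 1 M aqueous HCl and pentane/Et2O at rt should then release 10.

3. Step 1. Incomplete geometric control in the isomerisation would leave Z-propenyl material that is carried through the ether and hydrazone stages and is hard to separate.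
 Fallback, from 3 to 4, taking the E geometry from a defined reagent: alkylation of commercial 4-bromo-2,6-dimethoxyphenol with 3 (K2CO3, acetone, reflux) should give 2-(4-bromo-2,6-dimethoxyphenoxy)-1-(3,4,5-trimethoxyphenyl)ethanone F5. Suzuki–Miyaura coupling of F5 with (E)-prop-1-enylboronic acid pinacol ester (Pd(dppf)Cl2, K3PO4, dioxane/water, 80 °C) should give 4 with retention of the E double bond.

**Further compounds**

F1 | step 4 | methyl (2S)-2-[2,6-dimethoxy-4-((E)-prop-1-enyl)phenoxy]propanoate | C/C=C/c1cc(OC)c(O[C@@H](C)C(=O)OC)c(OC)c1
F2 | step 4 | (2S)-N-methoxy-N-methyl-2-[2,6-dimethoxy-4-((E)-prop-1-enyl)phenoxy]propanamide | C/C=C/c1cc(OC)c(O[C@@H](C)C(=O)N(C)OC)c(OC)c1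
F3 | step 4 | 3,4,5-trimethoxyphenylmagnesium bromide | COc1cc([Mg]Br)cc(OC)c1OC
F4 | step 5 | N-methylhydrazonium iodide of 9 (8S; pyrrolidine carbon S) | C/C=C/c1cc(OC)c(O[C@@H](C)C(=N[N+]2(C)CCC[C@H]2COC)c2cc(OC)c(OC)c(OC)c2)c(OC)c1.[I-]
F5 | step 1 | 2-(4-bromo-2,6-dimethoxyphenoxy)-1-(3,4,5-trimethoxyphenyl)ethanone | COc1cc(Br)cc(OC)c1OCC(=O)c1cc(OC)c(OC)c(OC)c1
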